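**Retrosynthetic overview**
1. Target 14 ⇒ one global acidolysis of the tert-butyl ester / bis-acetonide 13.
2. 13 ⇒ three-component linchpin union: alcohol 10 + Ph3P=C=C=O + aldehyde 7. The cinnamate C=C and the ester are made together, so no preformed cinnamic acid is esterified.
3. 7 ⇒ phosphine-catalysed α-umpolung addition/lactonisation of 3,4-dihydroxybenzaldehyde onto aryl ynoate 4 (key step; sets ring regiochemistry and Z-geometry).
4. 4 ⇒ aryl bromide 1 + orthoester-masked propiolate. 10 ⇒ Grignard of 1 + tert-butyl (R)-glycidate; the stereocentre is carried over from the epoxide untouched.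
5. Ring order: the 1,4-benzodioxin-2-one is the only ring built (step 2); all arenes and acetonides are bought.

Assumption: 1 and tert-butyl (2R)-oxirane-2-carboxylate 8 (≥98 % ee) are bought as catalogue building blocks.

**Step 1**
Reactants: 1 5-bromo-2,2-dimethyl-1,3-benzodioxole; 2 3,3,3-triethoxyprop-1-yne
Product: 4 ethyl 3-(2,2-dimethyl-1,3-benzodioxol-5-yl)prop-2-ynoate, via alkynyl orthoester 3 (not isolated)
Conditions: PdCl2(MeCN)2 (2 mol %), XPhos (6 mol %), Cs2CO3, MeCN, 80 °C; then TsOH·H2O (cat.), THF/H2O, rt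
Reagents that add atoms: water, O
Why: Copper-free Sonogashira coupling with the orthoester-masked propiolate (no base-induced Michael oligomerisation, unlike ethyl propiolate), then mild acid hydrolysis of the orthoester to the ethyl ester, which the catechol acetonide tolerates.

**Step 2**
Reactants: 4 ethyl 3-(2,2-dimethyl-1,3-benzodioxol-5-yl)prop-2-ynoate; 5 3,4-dihydroxybenzaldehyde (1.2 equiv)
Product: 7 (2Z)-2-[(2,2-dimethyl-1,3-benzodioxol-5-yl)methylidene]-3-oxo-2,3-dihydro-1,4-benzodioxine-6-carbaldehyde, via open-chain aryloxyacrylate 6 (not isolated)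
Conditions: PPh3 (20 mol %), toluene/1,4-dioxane, 100 °C; then CSA (30 mol %), 5 Å MS, 100 °C (EtOH removed)
Reagents that add atoms: none
Why: Proposed new method: PPh3 adds to the β-carbon of ynoate 4, the vinyl anion is protonated by the most acidic proton present (4-OH of 5, para to CHO, pKa ≈ 7), and the ion-paired 4-phenoxide adds to the α-carbon of the vinylphosphonium; proton shift and loss of PPh3 give the thermodynamically preferred (Z)-α-aryloxycinnamate 6 (aryl cis to O), whose remaining 3-OH closes the six-membered aryl lactone under acid with loss of EtOH, so the enol-ether oxygen ends up para and the lactone oxygen meta to the formyl group as the target requires; the closest known reaction type is the Trost-type phosphine-catalysed α-addition of N–H pronucleophiles to aryl propiolates, together with phosphine-catalysed umpolung addition/cyclisation of catechol onto 2-alkynoates.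

**Step 3**
Reactants: 1 5-bromo-2,2-dimethyl-1,3-benzodioxole; 8 tert-butyl (2R)-oxirane-2-carboxylate
Product: 10 tert-butyl (2R)-3-(2,2-dimethyl-1,3-benzodioxol-5-yl)-2-hydroxypropanoate, via arylmagnesium bromide 9 (not isolated)
Conditions: Mg, THF, 45 °C; then CuI (10 mol %), 8, THF, −40 → −20 °C; aq NH4Cl
Reagents that add atoms: none
Why: Grignard formation and copper-catalysed SN2 epoxide opening at the unsubstituted CH2 terminus (faster at −40 °C than addition to the hindered tert-butyl ester); the C2–O bond is never broken, so the (R) centre of 8 becomes the (R)-α-hydroxy ester centre of 10 unchanged.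

**Step 4**
Reactants: 10 tert-butyl (2R)-3-(2,2-dimethyl-1,3-benzodioxol-5-yl)-2-hydroxypropanoate; 11 (triphenylphosphoranylidene)ketene (Bestmann ylide); 7 (2Z)-2-[(2,2-dimethyl-1,3-benzodioxol-5-yl)methylidene]-3-oxo-2,3-dihydro-1,4-benzodioxine-6-carbaldehyde
Product: 13 tert-butyl (2R)-3-(2,2-dimethyl-1,3-benzodioxol-5-yl)-2-{[(2E)-3-{(2Z)-2-[(2,2-dimethyl-1,3-benzodioxol-5-yl)methylidene]-3-oxo-2,3-dihydro-1,4-benzodioxin-6-yl}prop-2-enoyl]oxy}propanoate, via ylide ester 12 (not isolated)
Conditions: 10, 11 and 7 together, toluene, 70 °C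
Reagents that add atoms: none
Why: Three-component Bestmann-ylide esterification/Wittig: the O–H of 10 adds across Ph3P=C=C=O to give stabilised ylide 12, which is trapped at once by aldehyde 7 (faster than intramolecular Wittig onto the hindered tert-butyl ester) to give the (E)-cinnamate; conditions are neutral, so the aryl lactone and the α-stereocentre are untouched.

**Step 5**
Reactants: 13 (protected target, as named in step 4)
Product: 14 (2R)-3-(3,4-dihydroxyphenyl)-2-{[(2E)-3-{(2Z)-2-[(3,4-dihydroxyphenyl)methylidene]-3-oxo-2,3-dihydro-1,4-benzodioxin-6-yl}prop-2-enoyl]oxy}propanoic acid (CNP0141754.1)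
Conditions: TFA/H2O (9:1), 0 °C → rt; evaporation, RP-HPLC
Reagents that add atoms: none
Why: Global acid deprotection removes both catechol acetonides (as acetone) and the tert-butyl ester (as isobutene) in one operation, while the aryl enol-lactone, the cinnamate ester, both alkenes and the α-acyloxy stereocentre should be inert to TFA at room temperature.

**Compound list**
1 | 5-bromo-2,2-dimethyl-1,3-benzodioxole | CC1(C)Oc2ccc(Br)cc2O1 | starting material
2 | 3,3,3-triethoxyprop-1-yne | C#CC(OCC)(OCC)OCC | starting material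
3 | 2,2-dimethyl-5-(3,3,3-triethoxyprop-1-yn-1-yl)-1,3-benzodioxole | CCOC(OCC)(OCC)C#Cc1ccc2OC(C)(C)Oc2c1 | intermediate (not isolated)
4 | ethyl 3-(2,2-dimethyl-1,3-benzodioxol-5-yl)prop-2-ynoate | CCOC(=O)C#Cc1ccc2OC(C)(C)Oc2c1 | intermediate
5 | 3,4-dihydroxybenzaldehyde | O=Cc1ccc(O)c(O)c1 | starting material
6 | ethyl (2Z)-3-(2,2-dimethyl-1,3-benzodioxol-5-yl)-2-(4-formyl-2-hydroxyphenoxy)prop-2-enoate | CCOC(=O)/C(=C/c1ccc2OC(C)(C)Oc2c1)Oc1ccc(C=O)cc1O | intermediate (not isolated)
7 | (2Z)-2-[(2,2-dimethyl-1,3-benzodioxol-5-yl)methylidene]-3-oxo-2,3-dihydro-1,4-benzodioxine-6-carbaldehyde (CHO para to the enol-ether O, meta to the lactone O) | O=Cc1ccc2c(c1)OC(=O)/C(=C/c1ccc3OC(C)(C)Oc3c1)O2 | intermediate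
8 | tert-butyl (2R)-oxirane-2-carboxylate | CC(C)(C)OC(=O)[C@H]1CO1 | starting material
9 | (2,2-dimethyl-1,3-benzodioxol-5-yl)magnesium bromide | CC1(C)Oc2ccc([Mg]Br)cc2O1 | intermediate (not isolated)
10 | tert-butyl (2R)-3-(2,2-dimethyl-1,3-benzodioxol-5-yl)-2-hydroxypropanoate | CC(C)(C)OC(=O)[C@H](O)Cc1ccc2OC(C)(C)Oc2c1 | intermediate
11 | (triphenylphosphoranylidene)ketene | O=C=C=P(c1ccccc1)(c1ccccc1)c1ccccc1 | starting material
12 | tert-butyl (2R)-3-(2,2-dimethyl-1,3-benzodioxol-5-yl)-2-{[(triphenyl-λ5-phosphanylidene)acetyl]oxy}propanoate | CC(C)(C)OC(=O)[C@H](OC(=O)C=P(c1ccccc1)(c1ccccc1)c1ccccc1)Cc1ccc2OC(C)(C)Oc2c1 | intermediate (not isolated)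
13 | tert-butyl (2R)-3-(2,2-dimethyl-1,3-benzodioxol-5-yl)-2-{[(2E)-3-{(2Z)-2-[(2,2-dimethyl-1,3-benzodioxol-5-yl)methylidene]-3-oxo-2,3-dihydro-1,4-benzodioxin-6-yl}prop-2-enoyl]oxy}propanoate | O=C(/C=C/c1ccc2c(c1)OC(=O)/C(=C/c1ccc3OC(C)(C)Oc3c1)O2)O[C@H](Cc1ccc2OC(C)(C)Oc2c1)C(=O)OC(C)(C)C | intermediate
14 | (2R)-3-(3,4-dihydroxyphenyl)-2-{[(2E)-3-{(2Z)-2-[(3,4-dihydroxyphenyl)methylidene]-3-oxo-2,3-dihydro-1,4-benzodioxin-6-yl}prop-2-enoyl]oxy}propanoic acid | O=C(/C=C/c1ccc2c(c1)OC(=O)/C(=C/c1ccc(O)c(O)c1)O2)O[C@H](Cc1ccc(O)c(O)c1)C(=O)O | target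

**Total step count:** 5. **Longest linear sequence:** 4 steps (1 → 4 → 7 → 13 → 14).

**Three steps most likely to fail**

Step 2 is the riskiest. PPh3 may add too slowly to the electron-rich ynoate, the 3-OH may compete and give the regioisomeric lactone, or the transient phosphorus ylide may be intercepted by the aldehyde. The fallback builds the ring classically and installs the benzylidene last; it sets out from 5 and comes back to the route at 13. Selective alkylation of the more acidic 4-OH of 5 with ethyl bromoacetate (NaHCO3, NaI, DMF, 40 °C) gives ethyl 2-(4-formyl-2-hydroxyphenoxy)acetate F1. CSA in refluxing toluene with removal of ethanol closes it to 3-oxo-2,3-dihydro-1,4-benzodioxine-6-carbaldehyde F2. F2 takes the place of 7 in the three-component coupling of step 4 with 10 and 11 and gives the parent-lactone cinnamate F3, which no longer carries an aldehyde. Soft enolisation of the lactone CH2 of F3 (TiCl4, Et3N, CH2Cl2, −78 → 0 °C) and addition to purchased 2,2-dimethyl-1,3-benzodioxole-5-carbaldehyde F4 gives the aldol adduct F5. F5 loses water in the same pot on warming to give the thermodynamically favoured Z-benzylidene lactone 13.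

Step 4 is second. The ylide ester 12 derives from an α-hydroxy ester and can undergo intramolecular Wittig reaction onto its own ester carbonyl to give a tetronate, and the hindered, weakly nucleophilic alcohol may add slowly to the cumulated ylide. The fallback separates acylation from olefination; it sets out from 10 and comes back at 13. Compound 10 is acylated with diethylphosphonoacetic acid (DCC, DMAP cat., CH2Cl2, 0 °C) to give the phosphonoacetate ester F6. Masamune–Roush Horner–Wadsworth–Emmons reaction of F6 with 7 (LiCl, i-Pr2NEt, MeCN, rt) gives 13 with E-selectivity; the phosphonate anion does not olefinate esters, and the conditions are too mild to epimerise the stereocentre or open the aryl lactone.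

Step 5 is third. The aryl enol-lactone may partly hydrolyse in aqueous TFA, or tert-butyl cations may alkylate the freed catechols. The fallback closes the lactone last, so no aryl lactone is present during acidolysis; it sets out from 6 and comes back at 14. Step 2 is stopped before the CSA stage and 6 is isolated. Ylide 12 is preformed from 10 and 11 (toluene, 60 °C) and then treated with 6 to give the open-chain protected cinnamate F7; the free phenol is tolerated by the stabilised ylide. TFA/H2O converts F7 into the fully deprotected seco ethyl ester F8. Anhydrous CSA in dioxane/toluene at 90 °C with removal of ethanol then closes the six-membered aryl lactone from the adjacent 3-OH, the only hydroxyl within reach of the ester, to give 14.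

**Further compounds**
F1 | step 2 | ethyl 2-(4-formyl-2-hydroxyphenoxy)acetate | CCOC(=O)COc1ccc(C=O)cc1O
F2 | step 2 | 3-oxo-2,3-dihydro-1,4-benzodioxine-6-carbaldehyde | O=Cc1ccc2c(c1)OC(=O)CO2
F3 | step 2 | tert-butyl (2R)-3-(2,2-dimethyl-1,3-benzodioxol-5-yl)-2-{[(2E)-3-(3-oxo-2,3-dihydro-1,4-benzodioxin-6-yl)prop-2-enoyl]oxy}propanoate | O=C(/C=C/c1ccc2c(c1)OC(=O)CO2)O[C@H](Cc1ccc2OC(C)(C)Oc2c1)C(=O)OC(C)(C)C
F4 | step 2 | 2,2-dimethyl-1,3-benzodioxole-5-carbaldehyde | CC1(C)Oc2ccc(C=O)cc2O1
F5 | step 2 | tert-butyl (2R)-3-(2,2-dimethyl-1,3-benzodioxol-5-yl)-2-{[(2E)-3-{2-[(2,2-dimethyl-1,3-benzodioxol-5-yl)(hydroxy)methyl]-3-oxo-2,3-dihydro-1,4-benzodioxin-6-yl}prop-2-enoyl]oxy}propanoate (diastereomer mixture at the two new centres) | O=C(/C=C/c1ccc2c(c1)OC(=O)C(C(O)c1ccc3OC(C)(C)Oc3c1)O2)O[C@H](Cc1ccc2OC(C)(C)Oc2c1)C(=O)OC(C)(C)C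
F6 | step 4 | tert-butyl (2R)-2-{[(diethoxyphosphoryl)acetyl]oxy}-3-(2,2-dimethyl-1,3-benzodioxol-5-yl)propanoate | CCOP(=O)(OCC)CC(=O)O[C@H](Cc1ccc2OC(C)(C)Oc2c1)C(=O)OC(C)(C)C
F7 | step 5 | tert-butyl (2R)-3-(2,2-dimethyl-1,3-benzodioxol-5-yl)-2-{[(2E)-3-(4-{[(1Z)-2-(2,2-dimethyl-1,3-benzodioxol-5-yl)-1-(ethoxycarbonyl)ethenyl]oxy}-3-hydroxyphenyl)prop-2-enoyl]oxy}propanoate | CCOC(=O)/C(=C/c1ccc2OC(C)(C)Oc2c1)Oc1ccc(/C=C/C(=O)O[C@H](Cc2ccc3OC(C)(C)Oc3c2)C(=O)OC(C)(C)C)cc1O
F8 | step 5 | (2R)-3-(3,4-dihydroxyphenyl)-2-{[(2E)-3-(4-{[(1Z)-2-(3,4-dihydroxyphenyl)-1-(ethoxycarbonyl)ethenyl]oxy}-3-hydroxyphenyl)prop-2-enoyl]oxy}propanoic acid | CCOC(=O)/C(=C/c1ccc(O)c(O)c1)Oc1ccc(/C=C/C(=O)O[C@H](Cc2ccc(O)c(O)c2)C(=O)O)cc1O
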